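**Plan**

1. Retrosynthesis: the catechol is traced back to its dimethyl ether; the pyranone is opened at O1'–C2' (enol lactone) and at C5'–C6' (bond from a side-chain methyl group to an oxalyl carbon); the carbocycle is cut at C1–C2 and C3–C4 (photoenol Diels–Alder, the C3=C4 alkene arising by loss of water); last, the aryl–CH2 bond of the side chain is cut.
2. Forward: the 3-methylbut-2-enoate chain is joined to the arene, the carbocyclic ring is closed by cycloaddition and dehydrated, the pyranone ring is grown on the finished core, and the two phenols are freed at the end.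
3. Enabling feature: the ring made of O1', C2'(=O), C3', C4' (bonded to C1), C5' and C6' (bearing CO2H) is the enol lactone of a 3-substituted 5-oxalylpent-2-enoate, so it can be grown from the methyl group of a 3-methylbut-2-enoate hung on C1; C1–H lies γ to that ester, and the carboxyl on C2 can be held as a carboxylate that alkoxide cannot enolise.
4. Stereochemistry: C1 (R) and C2 (S) are set together in a titanium TADDOLate-controlled cycloaddition (trans from an E,E-dienol and an exo ester); in the pyranone-forming step C2 is frozen as its carboxylate and C1 rests in the trans arrangement that C2 dictates.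

Key step: step 4

Assumption: the (R,R) antipode of TADDOL is taken to deliver the cycloadduct of step 2 as drawn (if the sense of induction is opposite, the (S,S) ligand is used instead); the side-chain double bond is drawn E throughout, its geometry being erased at the dienolate stage of step 4.

**Route**

Step 1
Reactants: 1 (2-formyl-4,5-dimethoxyphenyl)boronic acid; 2 ethyl (E)-4-bromo-3-methylbut-2-enoate
Product: 3 ethyl (E)-4-(2-formyl-4,5-dimethoxyphenyl)-3-methylbut-2-enoate
Conditions: Pd(PPh3)4 (5 mol %), K2CO3, THF/H2O (10:1), 45 °C, Ar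
Reagents that add atoms: none
Why: Suzuki–Miyaura coupling of an arylboronic acid with an allylic bromide, in which the allylpalladium intermediate should be arylated at its unsubstituted CH2 terminus so that the enoate stays conjugated, the mild carbonate base and low temperature being chosen to spare the aldehyde and the γ-acidic benzylic CH2.

Step 2
Reactants: 3 ethyl (E)-4-(2-formyl-4,5-dimethoxyphenyl)-3-methylbut-2-enoate; 4 di-tert-butyl fumarate
Product: 6 di-tert-butyl (1R,2R,3S,4R)-4-[(E)-4-ethoxy-4-oxobut-2-en-2-yl]-1-hydroxy-6,7-dimethoxy-1,2,3,4-tetrahydronaphthalene-2,3-dicarboxylate, via photoenol 5 (not isolated)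
Conditions: Ti(OiPr)4 (1.5 equiv), (R,R)-TADDOL [(4R,5R)-2,2-dimethyl-α,α,α',α'-tetraphenyl-1,3-dioxolane-4,5-dimethanol, 1.5 equiv], 4 (3 equiv), hν (365 nm), toluene, rt, Ar
Reagents that add atoms: none
Why: Enantioselective photoenolisation/Diels–Alder reaction, in which 1,5-hydrogen transfer in the excited aldehyde gives the E,E-hydroxy-o-quinodimethane 5 that is held on the chiral titanium diolate together with one ester carbonyl of 4, so that this ester should add endo and cis to the hydroxyl, the other ester should end up trans to the outward-pointing side chain, and the diolate should shield one face of the bound dienol and thus fix all four centres (1R,2R,3S,4R) in absolute terms.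

Step 3
Reactants: 6 di-tert-butyl (1R,2R,3S,4R)-4-[(E)-4-ethoxy-4-oxobut-2-en-2-yl]-1-hydroxy-6,7-dimethoxy-1,2,3,4-tetrahydronaphthalene-2,3-dicarboxylate
Product: 8 (1R,2S)-1-[(E)-4-ethoxy-4-oxobut-2-en-2-yl]-6,7-dimethoxy-1,2-dihydronaphthalene-2,3-dicarboxylic acid, via di-tert-butyl dihydronaphthalene diester 7 (not isolated)
Conditions: TFA/CH2Cl2 (1:1), 0 °C → rt
Reagents that add atoms: none
Why: Acid-mediated E1 dehydration followed by tert-butyl ester acidolysis, in which the benzylic alcohol para to a methoxy group should ionise readily and lose the adjacent α-proton to give the aryl-conjugated acrylate, both tert-butyl esters should then leave as isobutene, and the ethyl enoate and the two remaining stereocentres (C3 and C4 of 6, which become C2 and C1 of 8) are not touched.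

Step 4
Reactants: 8 (1R,2S)-1-[(E)-4-ethoxy-4-oxobut-2-en-2-yl]-6,7-dimethoxy-1,2-dihydronaphthalene-2,3-dicarboxylic acid; 9 diethyl oxalate
Product: 11 (1R,2S)-1-(6-carboxy-2-oxo-2H-pyran-4-yl)-6,7-dimethoxy-1,2-dihydronaphthalene-2,3-dicarboxylic acid, via oxalyl adduct 10 (not isolated)
Conditions: KOEt (5 equiv), (CO2Et)2 (3 equiv), THF/EtOH, 0 → 45 °C, Ar; then 6 M HCl/AcOH, 80 °C
Reagents that add atoms: water, O
Why: Ethoxide first turns 8 into its 2,3-dicarboxylate and then reversibly deprotonates the side chain to its dienolate, which is C-acylated by 9 at the γ-methyl carbon (new C5'–C6' bond) to give the enolate of 10. This is the vinylogous Claisen condensation long used to convert 3-methylbut-2-enoates and oxalate into 4-substituted 2-pyranone-6-carboxylic acids. On acidification and heating the C6' enol oxygen should attack the butenoate carbonyl in a 6-exo-trig acyl substitution (new O1'–C2' bond, ethanol lost), keto–enol equilibration supplying the cis arrangement that closure needs, and the remaining oxalyl ethyl ester is hydrolysed in the same pot. No stereocentre is formed: C2 keeps its configuration because a carboxylate cannot be enolised by ethoxide, and C1, which can be deprotonated reversibly, should settle in the more stable trans arrangement dictated by C2. The step needs acylation at the methyl group and not at C1 or the α-carbon, and reversibility secures this, since the C1 adduct is quaternary, cannot form an enolate and reverts, the α-adduct gives only a cross-conjugated enolate, and the methyl adduct alone is drained as a fully conjugated, doubly stabilised enolate. The charges on the C2 and C3 carboxylates should also keep ethoxide from shifting the C3=C4 double bond or aromatising the ring.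

Step 5
Reactants: 11 (1R,2S)-1-(6-carboxy-2-oxo-2H-pyran-4-yl)-6,7-dimethoxy-1,2-dihydronaphthalene-2,3-dicarboxylic acid
Product: 12 (1R,2S)-1-(6-carboxy-2-oxo-2H-pyran-4-yl)-6,7-dihydroxy-1,2-dihydronaphthalene-2,3-dicarboxylic acid
Conditions: BBr3 (10 equiv), CH2Cl2, −78 °C → rt; then H2O, 0 °C
Reagents that add atoms: none
Why: Lewis acid cleavage of aryl methyl ethers, in which BBr3 coordinates each ether oxygen and bromide removes the methyl group by SN2 displacement, while the carboxylic acids and the pyranone lactone are only complexed and should be restored on aqueous work-up, with no stereocentre affected.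

**Compound list**

1 | (2-formyl-4,5-dimethoxyphenyl)boronic acid | O=Cc1cc(OC)c(OC)cc1B(O)O | starting material
2 | ethyl (E)-4-bromo-3-methylbut-2-enoate | CCOC(=O)/C=C(\C)CBr | starting material
3 | ethyl (E)-4-(2-formyl-4,5-dimethoxyphenyl)-3-methylbut-2-enoate | CCOC(=O)/C=C(\C)Cc1cc(OC)c(OC)cc1C=O | intermediate
4 | di-tert-butyl fumarate | CC(C)(C)OC(=O)/C=C/C(=O)OC(C)(C)C | starting material
5 | E,E-photoenol of 3 (hydroxy-o-quinodimethane), ethyl (2E,4E)-4-[(6E)-6-(hydroxymethylidene)-3,4-dimethoxycyclohexa-2,4-dien-1-ylidene]-3-methylbut-2-enoate | O/C=C1\C=C(OC)C(OC)=C\C1=C/C(C)=C/C(=O)OCC | intermediate (not isolated)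
6 | di-tert-butyl (1R,2R,3S,4R)-4-[(E)-4-ethoxy-4-oxobut-2-en-2-yl]-1-hydroxy-6,7-dimethoxy-1,2,3,4-tetrahydronaphthalene-2,3-dicarboxylate (1-OH/2-ester cis, 2,3-trans, 3,4-trans) | CC(C)(C)OC(=O)[C@H]1[C@@H](O)c2cc(OC)c(OC)cc2[C@@H](/C(C)=C/C(=O)OCC)[C@@H]1C(=O)OC(C)(C)C | intermediate
7 | di-tert-butyl (1R,2S)-1-[(E)-4-ethoxy-4-oxobut-2-en-2-yl]-6,7-dimethoxy-1,2-dihydronaphthalene-2,3-dicarboxylate | CC(C)(C)OC(=O)C1=Cc2cc(OC)c(OC)cc2[C@@H](/C(C)=C/C(=O)OCC)[C@@H]1C(=O)OC(C)(C)C | intermediate (not isolated)
8 | (1R,2S)-1-[(E)-4-ethoxy-4-oxobut-2-en-2-yl]-6,7-dimethoxy-1,2-dihydronaphthalene-2,3-dicarboxylic acid (trans) | OC(=O)C1=Cc2cc(OC)c(OC)cc2[C@@H](/C(C)=C/C(=O)OCC)[C@@H]1C(=O)O | intermediate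
9 | diethyl oxalate | CCOC(=O)C(=O)OCC | starting material
10 | (1R,2S)-1-[(E)-1,6-diethoxy-1,5,6-trioxohex-2-en-3-yl]-6,7-dimethoxy-1,2-dihydronaphthalene-2,3-dicarboxylic acid (oxalyl adduct, present in the flask as its potassium enolate and dicarboxylate, drawn in the neutral keto form) | OC(=O)C1=Cc2cc(OC)c(OC)cc2[C@@H](/C(CC(=O)C(=O)OCC)=C/C(=O)OCC)[C@@H]1C(=O)O | intermediate (not isolated)
11 | (1R,2S)-1-(6-carboxy-2-oxo-2H-pyran-4-yl)-6,7-dimethoxy-1,2-dihydronaphthalene-2,3-dicarboxylic acid | OC(=O)C1=Cc2cc(OC)c(OC)cc2[C@@H](c2cc(C(=O)O)oc(=O)c2)[C@@H]1C(=O)O | intermediate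
12 | (1R,2S)-1-(6-carboxy-2-oxo-2H-pyran-4-yl)-6,7-dihydroxy-1,2-dihydronaphthalene-2,3-dicarboxylic acid (CNP0195322.1) | O=C(O)C1=Cc2cc(O)c(O)cc2[C@@H](c2cc(C(=O)O)oc(=O)c2)[C@@H]1C(=O)O | target

**Step count and risks**

Total step count: 5. Longest linear sequence: 5 steps (from 1 or 2 to 12).

Steps most likely to fail, riskiest first:

Step 2. The titanium diolate may discriminate poorly between the dienol faces when the dienophile is a bulky tert-butyl ester. Photoenol 5 may also be lost by reketonisation, by sensitised E/Z isomerisation of the enoate, or by 6π-electrocyclisation of a Z-configured dienol onto the pendant alkene. Fallback (sets out from 3, returns at 8): irradiation of 3 with 4 in toluene without titanium or ligand should give, through the same photoenol 5, the hydroxyl-endo cycloadduct as a racemate, racemic di-tert-butyl hydroxytetralin diester F1. TFA as in step 3 should give racemic trans diacid F2. Classical resolution by fractional crystallisation with 1-phenylethylamine should give the bis(1-phenylethylammonium) salt of the (1R,2S) acid F3, the amine antipode being chosen so that this salt is the less soluble one. Partition between aqueous HCl and EtOAc then returns 8.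

Step 4. Dienolate formation may be sluggish in a poorly soluble tripotassium salt. The enoate may deconjugate toward the exocyclic C1 alkylidene. Protonation at C1 during acidification may be kinetic and erode the trans relationship. The dihydronaphthalene may aromatise oxidatively if air is admitted. Fallback (sets out from 1, returns at 11): the same annulation is run first on the simplest substrate and the finished pyranone is carried through the ring construction.
- Ethyl 3-methylbut-2-enoate and 9 with KOEt, then HCl/EtOH, should give ethyl 4-methyl-2-oxo-2H-pyran-6-carboxylate F4.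
- Wohl–Ziegler bromination (NBS, AIBN, PhCF3, reflux) should give ethyl 4-(bromomethyl)-2-oxo-2H-pyran-6-carboxylate F5.
- Suzuki–Miyaura coupling with 1 (Pd(PPh3)4, KF, THF, 45 °C) should give ethyl 4-[(2-formyl-4,5-dimethoxyphenyl)methyl]-2-oxo-2H-pyran-6-carboxylate F6.
- Irradiation with 4 under the conditions of step 2 should give, through the pyranonyl photoenol F7 (not isolated), the hydroxytetralin adduct carrying the pyranone ester F8.
- TFA as in step 3 should give the dihydronaphthalene diacid with the ethyl pyranone-6-carboxylate F9.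
- 6 M HCl/AcOH at 80 °C hydrolyses that ethyl ester to 11.

Step 1. The ortho-formyl boronic acid may protodeboronate. The product may undergo base-induced intramolecular vinylogous aldol condensation (dienolate attack on the aldehyde, then dehydration to a naphthoate). The double bond may migrate into conjugation with the arene. Fallback (sets out from 2, returns at 3): coupling of 2 with commercial 3,4-dimethoxyphenylboronic acid under the same palladium conditions should give ethyl (E)-4-(3,4-dimethoxyphenyl)-3-methylbut-2-enoate F10, which has no aldehyde and cannot cyclise. Rieche formylation (Cl2CHOMe, TiCl4, CH2Cl2, −20 → 0 °C) should then take place para to a methoxy group and ortho to the alkyl chain and give 3.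

**Further compounds**

F1 | step 2 | racemic di-tert-butyl (1R*,2R*,3S*,4R*)-4-[(E)-4-ethoxy-4-oxobut-2-en-2-yl]-1-hydroxy-6,7-dimethoxy-1,2,3,4-tetrahydronaphthalene-2,3-dicarboxylate (both enantiomers) | CC(C)(C)OC(=O)[C@H]1[C@@H](O)c2cc(OC)c(OC)cc2[C@@H](/C(C)=C/C(=O)OCC)[C@@H]1C(=O)OC(C)(C)C.CC(C)(C)OC(=O)[C@@H]1[C@H](O)c2cc(OC)c(OC)cc2[C@H](/C(C)=C/C(=O)OCC)[C@H]1C(=O)OC(C)(C)C
F2 | step 2 | racemic trans-1-[(E)-4-ethoxy-4-oxobut-2-en-2-yl]-6,7-dimethoxy-1,2-dihydronaphthalene-2,3-dicarboxylic acid (both enantiomers) | OC(=O)C1=Cc2cc(OC)c(OC)cc2[C@@H](/C(C)=C/C(=O)OCC)[C@@H]1C(=O)O.OC(=O)C1=Cc2cc(OC)c(OC)cc2[C@H](/C(C)=C/C(=O)OCC)[C@H]1C(=O)O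
F3 | step 2 | bis(1-phenylethylammonium) (1R,2S)-1-[(E)-4-ethoxy-4-oxobut-2-en-2-yl]-6,7-dimethoxy-1,2-dihydronaphthalene-2,3-dicarboxylate (the structure does not show the hand of the amine) | [O-]C(=O)C1=Cc2cc(OC)c(OC)cc2[C@@H](/C(C)=C/C(=O)OCC)[C@@H]1C(=O)[O-].CC([NH3+])c1ccccc1.CC([NH3+])c1ccccc1
F4 | step 4 | ethyl 4-methyl-2-oxo-2H-pyran-6-carboxylate | CCOC(=O)c1cc(C)cc(=O)o1
F5 | step 4 | ethyl 4-(bromomethyl)-2-oxo-2H-pyran-6-carboxylate | CCOC(=O)c1cc(CBr)cc(=O)o1
F6 | step 4 | ethyl 4-[(2-formyl-4,5-dimethoxyphenyl)methyl]-2-oxo-2H-pyran-6-carboxylate | CCOC(=O)c1cc(Cc2cc(OC)c(OC)cc2C=O)cc(=O)o1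
F7 | step 4 | E,E-photoenol of F6, ethyl 4-{(E)-[(6E)-6-(hydroxymethylidene)-3,4-dimethoxycyclohexa-2,4-dien-1-ylidene]methyl}-2-oxo-2H-pyran-6-carboxylate | O/C=C1\C=C(OC)C(OC)=C\C1=C/c1cc(C(=O)OCC)oc(=O)c1
F8 | step 4 | di-tert-butyl (1R,2R,3S,4R)-4-[6-(ethoxycarbonyl)-2-oxo-2H-pyran-4-yl]-1-hydroxy-6,7-dimethoxy-1,2,3,4-tetrahydronaphthalene-2,3-dicarboxylate | CC(C)(C)OC(=O)[C@H]1[C@@H](O)c2cc(OC)c(OC)cc2[C@@H](c2cc(C(=O)OCC)oc(=O)c2)[C@@H]1C(=O)OC(C)(C)C
F9 | step 4 | (1R,2S)-1-[6-(ethoxycarbonyl)-2-oxo-2H-pyran-4-yl]-6,7-dimethoxy-1,2-dihydronaphthalene-2,3-dicarboxylic acid | OC(=O)C1=Cc2cc(OC)c(OC)cc2[C@@H](c2cc(C(=O)OCC)oc(=O)c2)[C@@H]1C(=O)O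
F10 | step 1 | ethyl (E)-4-(3,4-dimethoxyphenyl)-3-methylbut-2-enoate | CCOC(=O)/C=C(\C)Cc1ccc(OC)c(OC)c1
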